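## Analysis of the target

Lignan numbering is used throughout. Ring A is C1–C6 (C1 bears C7H2, C2 is the biaryl carbon, C3 carries OH, C4 and C5 carry OMe, C6 is H). Ring B is C1'–C6' (C1' bears C7', C2' is the biaryl carbon, C3'–C5' carry OMe, C6' is H). The chain is C7–C8(–C9H2–O)–C8'(–C9'H3)–C7'(–O).

The target 15 is a dibenzocyclooctadiene whose eight-membered ring (C1–C2–C2'–C1'–C7'–C8'–C8–C7) is spanned from C7' to C8 by an O–C9H2 bridge. C7', C8', C8, C9 and O therefore form a tetrahydrofuran, and the whole is a bicyclo[5.2.1] frame with C7' and C8 as bridgeheads. The three contiguous stereocentres are 7'R, 8'R and 8R: ring B at C7' and C7 at C8 are cis on the tetrahydrofuran because they belong to the eight-membered ring, and the methyl group at C8' is trans to both. The C2–C2' axis is tetra-ortho-substituted (C1 and C3–OH on ring A, C1' and C3'–OMe on ring B) and is locked by the bridge. Sensitive groups are the C7'–O benzylic ether para to the 4'-OMe group (ionisation in acid, hydrogenolysis), the free phenol and two electron-rich rings, and one hydroxyl must be kept apart from five methoxy groups. The difficulty is the combination of a medium ring, a hindered axis and a bridge. In addition, C1' is para to the central 4'-OMe and is the least nucleophilic carbon of ring B, and any cation at C7' in an open precursor is within reach of C6 of ring A through a six-membered transition state. Two features are used here: the phenol oxygen on C3 and C7' on C1' face each other across the axis (O–C3–C2–C2'–C1'–C7', a six-membered lactone), and the C8–C8' and O–C7' bonds together make up a γ-lactone on a styrene.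

## Retrosynthetic reasoning

15 to 14: the O–C7' bond is cut. In the forward direction the benzylic cation at C7' is captured by the C9 hydroxyl. Because the eight-membered ring already exists, only the cis bridge can close, and neither the phenol oxygen nor ring A can reach C7'. Triol 14 comes from lactone 13 by hydride reduction, so the oxygen on C7' is in place from the lactone stage.

13 to 12: a second ester is added at C8. With two equal esters C8 is not a stereocentre while the C–C bond is made. The surplus ester is removed once the bridge has fixed C8 as a bridgehead.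

12 to 11 (key disconnection): C8–C8' and O–C7' are cut together. This removes the eight-membered ring, the lactone ring and all three stereocentres in one operation and leaves biaryl 11, whose only stereo element is the axis. The cut is made here because C8–C8' can be formed from a malonyl radical and a styrene, where the benzylic radical settles the regiochemistry and no arene has to act as a nucleophile. Cuts at C1'–C7' or C1–C7 would need Friedel–Crafts chemistry at the wrong positions. The forward reaction with Mn(OAc)3 has to close an eight-membered ring by radical addition and then trap the oxidised benzylic position with an ester oxygen.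

11 to 8: the (E)-propenyl group comes from aldehyde 10 by ethylidenation, 10 from benzylic alcohol 9 by oxidation, and 9 from 8 by acylation of the phenol. The pivalate keeps the axis stable at the aldehyde stage (no lactol) and shields the phenol from the oxidant.

8 to 7: the axis. The phenol oxygen and C7' are tied into the six-membered biaryl lactone 7, which is configurationally labile. Reductive opening with a chiral borane reagent sets the axis by dynamic kinetic resolution and at the same time releases the phenol that the target needs and C7' as CH2OH.

7 to 4 and 5: the C2–C2' bond is cut inside ester 6. Intramolecular palladium-catalysed arylation can only occur at C2 of ring A (the other position ortho to the ester oxygen carries OMe), and the bromine of commercial acid 5 fixes the position on ring B.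

4 to 1 and 2: the malonate arm comes from commercial aldehyde 1 and dimethyl malonate 2 by condensation and reduction.

## Alternatives that were turned down

Alternative 1: the textbook route cuts the C2–C2' biaryl bond last. The forward key step is an intramolecular reductive (Ullmann-type) coupling of dibromide A1 with Ni(cod)2, followed by debenzylation. It was turned down for these reasons:
- The key step forms a single bond, and A1 must already carry all three stereocentres, set one by one over about nine steps.
- A tetra-ortho-substituted biaryl has to form inside a bridged eight-membered ring from two hindered aryl halides, where protodehalogenation and oligomerisation compete.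
- A halogen-free oxidative variant cannot tell C2 from C6 on ring A, since both give eight-membered rings.
- The final debenzylation by hydrogenolysis runs next to the benzylic ether.

Alternative 2: the C1'–C7' bond is cut. The forward key step is a Friedel–Crafts closure of the oxocarbenium ion from lactol A2 with BF3·OEt2. The axis of A2 is tri-ortho-substituted and mobile, and the stereocentres come from lactone chemistry. It was turned down for these reasons:
- C1' is para to the twisted central methoxy group and meta to the other two, so it is the least nucleophilic carbon of ring B.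
- The same cation can be attacked by C6 of ring A (ortho to OMe, para to oxygen) through a six-membered transition state, and this tetralin-type closure should be faster than the eight-membered one.
- A blocking group at C6 would add steps and a second halogen.

Alternative 3: C7'–C8' and the lactone C–O bond are cut. The forward key step is a SmI2-mediated 8-endo ketyl–enoate cyclisation of aldehyde A3 with lactonisation in the same flask. It is the polarity-reversed twin of the chosen key step and would give 13 without a surplus ester. It was turned down for these reasons: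
- By the ring-closure model used below, the methyl group at C8' comes out right only from the (Z)-enoate arm of A3, the less stable isomer, which costs three to four extra steps from 1.
- The enoate would not survive the borane step, so the order of steps would have to change.
- Aryl aldehyde ketyls tend to pinacolise.
- C8 would be set by a kinetic protonation.

Key step: step 8

Remark 1: the given structure leaves the sense of the C2–C2' axis open. A ring-closure model of the bicyclo[5.2.1] frame (built by hand with standard bond lengths and angles) indicates that a (7'R,8R) bridge fits only the P twist (aS), so the target is taken as (aS,7'R,8R,8'R).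

Remark 2: the reduction in step 4 is written for the oxazaborolidine enantiomer that gives (aS)-8. The facial sense is to be established on the first run.

## Route

Step 1
Reactants: 1 3-hydroxy-4,5-dimethoxybenzaldehyde; 2 dimethyl malonate
Product: 4 dimethyl 2-[(3-hydroxy-4,5-dimethoxyphenyl)methyl]propanedioate, via arylidene malonate 3 (not isolated)
Conditions: piperidine (10 mol%), AcOH (10 mol%), toluene, reflux, Dean–Stark; then solvent switch to MeOH, H2 (1 atm), 10% Pd/C, rt
Reagents that add atoms: none
Why: Knoevenagel condensation with azeotropic removal of water, then hydrogenation of the electron-poor C=C bond of 3, which should leave the arene and the phenol untouched.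

Step 2
Reactants: 4 dimethyl 2-[(3-hydroxy-4,5-dimethoxyphenyl)methyl]propanedioate; 5 2-bromo-3,4,5-trimethoxybenzoic acid
Product: 6 dimethyl 2-({3-[(2-bromo-3,4,5-trimethoxybenzoyl)oxy]-4,5-dimethoxyphenyl}methyl)propanedioate
Conditions: DCC, DMAP (10 mol%), CH2Cl2, 0 °C to rt
Reagents that add atoms: none
Why: Steglich esterification; DMAP should carry the hindered aroyl group to the phenol, and the malonate C–H is not acylated under these neutral conditions.

Step 3
Reactants: 6 dimethyl 2-({3-[(2-bromo-3,4,5-trimethoxybenzoyl)oxy]-4,5-dimethoxyphenyl}methyl)propanedioate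
Product: 7 dimethyl 2-[(3,4,8,9,10-pentamethoxy-6-oxo-6H-benzo[c]chromen-1-yl)methyl]propanedioate
Conditions: Pd(OAc)2 (10 mol%), PPh3 (20 mol%), NaOAc (2 equiv), DMA, 130 °C
Reagents that add atoms: none
Why: Intramolecular palladium-catalysed direct arylation (oxidative addition into C–Br, concerted metalation–deprotonation, reductive elimination) closing a six-membered lactone; the ester tether leaves C2 of ring A as the only reachable C–H, so the C2–C2' bond should form with no regiochemical choice.

Step 4
Reactants: 7 dimethyl 2-[(3,4,8,9,10-pentamethoxy-6-oxo-6H-benzo[c]chromen-1-yl)methyl]propanedioate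
Product: 8 dimethyl 2-{[(aS)-6-hydroxy-2'-(hydroxymethyl)-4,5,4',5',6'-pentamethoxybiphenyl-2-yl]methyl}propanedioate
Conditions: the appropriate enantiomer of 2-methyl-CBS-oxazaborolidine (1.5 equiv), BH3·THF (4 equiv), THF, 30 °C; aqueous work-up
Reagents that add atoms: none
Why: Atroposelective CBS reduction under dynamic kinetic resolution; the two helical forms of lactone 7 interconvert fast and the oxazaborolidine–borane complex should reduce one of them faster, the reagent controlling the new axis; the ring-opened tetra-ortho biaryl is configurationally stable and the methyl esters are not reduced by borane at this temperature.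

Step 5
Reactants: 8 dimethyl 2-{[(aS)-6-hydroxy-2'-(hydroxymethyl)-4,5,4',5',6'-pentamethoxybiphenyl-2-yl]methyl}propanedioate
Product: 9 dimethyl 2-{[(aS)-6-(2,2-dimethylpropanoyloxy)-2'-(hydroxymethyl)-4,5,4',5',6'-pentamethoxybiphenyl-2-yl]methyl}propanedioate
Conditions: pivaloyl chloride (1.05 equiv), K2CO3, acetone, 0 °C
Reagents that add atoms: pivaloyl chloride, CC(C)(C)C(=O)Cl
Why: O-acylation of the phenoxide, which should be selective over the neutral primary alcohol; the pivalate prevents lactol formation (and loss of the axis) after the next step and protects the phenol from the oxidant of step 8.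

Step 6
Reactants: 9 dimethyl 2-{[(aS)-6-(2,2-dimethylpropanoyloxy)-2'-(hydroxymethyl)-4,5,4',5',6'-pentamethoxybiphenyl-2-yl]methyl}propanedioate
Product: 10 dimethyl 2-{[(aS)-6-(2,2-dimethylpropanoyloxy)-2'-formyl-4,5,4',5',6'-pentamethoxybiphenyl-2-yl]methyl}propanedioate
Conditions: MnO2 (activated, excess), CH2Cl2, rt
Reagents that add atoms: none
Why: Oxidation of a benzylic alcohol with MnO2 under neutral conditions; no epimerisable centre is present and the axis stays fixed because the phenol is acylated.

Step 7
Reactants: 10 dimethyl 2-{[(aS)-6-(2,2-dimethylpropanoyloxy)-2'-formyl-4,5,4',5',6'-pentamethoxybiphenyl-2-yl]methyl}propanedioate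
Product: 11 dimethyl 2-{[(aS)-6-(2,2-dimethylpropanoyloxy)-4,5,4',5',6'-pentamethoxy-2'-[(E)-prop-1-enyl]biphenyl-2-yl]methyl}propanedioate
Conditions: CrCl2 (8 equiv), CH3CHI2 (2 equiv), THF, rt
Reagents that add atoms: 1,1-diiodoethane, CC(I)I
Why: Takai–Utimoto ethylidenation through a geminal dichromium reagent, which should give the (E)-alkene; the conditions are not basic, so the malonate C–H and the pivalate are tolerated.

Step 8
Reactants: 11 dimethyl 2-{[(aS)-6-(2,2-dimethylpropanoyloxy)-4,5,4',5',6'-pentamethoxy-2'-[(E)-prop-1-enyl]biphenyl-2-yl]methyl}propanedioate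
Product: 12 methyl (aS,7'R,8R,8'R)-3-(2,2-dimethylpropanoyloxy)-4,5,3',4',5'-pentamethoxy-9-oxo-7',9-epoxy-2,2'-cyclolignane-8-carboxylate (bridged γ-lactone, ester exo on C8)
Conditions: Mn(OAc)3·2H2O (2.5 equiv), AcOH (0.005 M), 70 °C, argon
Reagents that add atoms: none
Why: Mn(OAc)3 oxidises the enol of the 2-benzylmalonate to an electrophilic malonyl radical at C8, which adds 8-endo-trig to the methyl-bearing carbon C8' of the electron-rich propenyl group and so closes the eight-membered ring; a second equivalent oxidises the resulting C7' benzylic radical to the 4'-methoxy-stabilised cation, which is captured by the carbonyl oxygen of the ester on the same face (five-membered closure on the cation), and acetate removes the methyl group to give the lactone. The closest known reaction types are the Mn(OAc)3 lactone annulation of styrenes with malonates, oxidative free-radical cyclisations of unsaturated malonates including 8-endo closures, and radical 8-endo additions to the propenyl group of biaryls of this kind. C8 carries two equal esters and is not stereogenic while the C–C bond forms, so no selectivity is needed there. C7' and C8 are controlled by the axis: with the P twist the eight-membered ring should close in only one conformation, in which the cation at C7' and one ester are syn on one face, so the O–C7' bond can only give 7'R with the bridge cis at C8 (8R), and the second ester ends exo. C8' is controlled by the alkene geometry: on that single trajectory the (E)-alkene places H syn and CH3 anti to ring B, which gives 8'R, whereas the (Z)-isomer would give the epimer. The step needs attack at C8' rather than C7' (secured by the benzylic radical and by polarity matching) and intramolecular rather than intermolecular addition (secured by dilution); once the ring is closed, C7' cannot reach ring A.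

Step 9
Reactants: 12 methyl (aS,7'R,8R,8'R)-3-(2,2-dimethylpropanoyloxy)-4,5,3',4',5'-pentamethoxy-9-oxo-7',9-epoxy-2,2'-cyclolignane-8-carboxylate
Product: 13 (aS,7'R,8R,8'R)-3-(2,2-dimethylpropanoyloxy)-4,5,3',4',5'-pentamethoxy-2,2'-cyclolignano-9,7'-lactone
Conditions: LiCl (3 equiv), H2O (2 equiv), DMSO, 150 °C
Reagents that add atoms: none
Why: Krapcho dealkoxycarbonylation (chloride attacks the ester methyl group, the carboxylate loses CO2 through the lactone enolate); the enolate double bond at the bridgehead is trans only within the nine-membered ring and should be accessible, and protonation at C8 can only return the bridgehead configuration fixed by the bicycle (8R).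

Step 10
Reactants: 13 (aS,7'R,8R,8'R)-3-(2,2-dimethylpropanoyloxy)-4,5,3',4',5'-pentamethoxy-2,2'-cyclolignano-9,7'-lactone
Product: 14 (aS,7'R,8R,8'R)-4,5,3',4',5'-pentamethoxy-2,2'-cyclolignane-3,7',9-triol
Conditions: LiAlH4 (excess), THF, 0 °C to rt; aqueous work-up
Reagents that add atoms: none
Why: Hydride reduction of the lactone to the 1,4-diol with cleavage of the aryl pivalate in the same operation; no bond to C7', C8 or C8' is broken.

Step 11
Reactants: 14 (aS,7'R,8R,8'R)-4,5,3',4',5'-pentamethoxy-2,2'-cyclolignane-3,7',9-triol
Product: 15 (aS,7'R,8R,8'R)-7',9-epoxy-4,5,3',4',5'-pentamethoxy-2,2'-cyclolignan-3-ol (CNP0322364.1)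
Conditions: TsOH·H2O (5 mol%), CH2Cl2, 4 Å molecular sieves, 0 °C to rt
Reagents that add atoms: none
Why: Acid-catalysed cycloetherification through the 4'-methoxy-stabilised benzylic cation at C7', captured by the C9 hydroxyl in a five-membered closure; only the cis bridge can form, so the axis and C8 return C7' as R, and neither the phenol oxygen nor C6 of ring A can reach C7'.

## Compound list

1 | 3-hydroxy-4,5-dimethoxybenzaldehyde | O=Cc1cc(O)c(OC)c(OC)c1 | starting material
2 | dimethyl malonate | COC(=O)CC(=O)OC | starting material
3 | dimethyl 2-[(3-hydroxy-4,5-dimethoxyphenyl)methylidene]propanedioate | COC(=O)C(=Cc1cc(O)c(OC)c(OC)c1)C(=O)OC | intermediate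
4 | dimethyl 2-[(3-hydroxy-4,5-dimethoxyphenyl)methyl]propanedioate | COC(=O)C(Cc1cc(O)c(OC)c(OC)c1)C(=O)OC | intermediate
5 | 2-bromo-3,4,5-trimethoxybenzoic acid | OC(=O)c1cc(OC)c(OC)c(OC)c1Br | starting material
6 | dimethyl 2-({3-[(2-bromo-3,4,5-trimethoxybenzoyl)oxy]-4,5-dimethoxyphenyl}methyl)propanedioate | COC(=O)C(Cc1cc(OC)c(OC)c(OC(=O)c2cc(OC)c(OC)c(OC)c2Br)c1)C(=O)OC | intermediate
7 | dimethyl 2-[(3,4,8,9,10-pentamethoxy-6-oxo-6H-benzo[c]chromen-1-yl)methyl]propanedioate | COC(=O)C(Cc1cc(OC)c(OC)c2OC(=O)c3cc(OC)c(OC)c(OC)c3-c12)C(=O)OC | intermediate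
8 | dimethyl 2-{[(aS)-6-hydroxy-2'-(hydroxymethyl)-4,5,4',5',6'-pentamethoxybiphenyl-2-yl]methyl}propanedioate (axis given in the name only) | COC(=O)C(Cc1cc(OC)c(OC)c(O)c1-c1c(CO)cc(OC)c(OC)c1OC)C(=O)OC | intermediate
9 | dimethyl 2-{[(aS)-6-(2,2-dimethylpropanoyloxy)-2'-(hydroxymethyl)-4,5,4',5',6'-pentamethoxybiphenyl-2-yl]methyl}propanedioate (axis given in the name only) | COC(=O)C(Cc1cc(OC)c(OC)c(OC(=O)C(C)(C)C)c1-c1c(CO)cc(OC)c(OC)c1OC)C(=O)OC | intermediate
10 | dimethyl 2-{[(aS)-6-(2,2-dimethylpropanoyloxy)-2'-formyl-4,5,4',5',6'-pentamethoxybiphenyl-2-yl]methyl}propanedioate (axis given in the name only) | COC(=O)C(Cc1cc(OC)c(OC)c(OC(=O)C(C)(C)C)c1-c1c(C=O)cc(OC)c(OC)c1OC)C(=O)OC | intermediate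
11 | dimethyl 2-{[(aS)-6-(2,2-dimethylpropanoyloxy)-4,5,4',5',6'-pentamethoxy-2'-[(E)-prop-1-enyl]biphenyl-2-yl]methyl}propanedioate (axis given in the name only) | COC(=O)C(Cc1cc(OC)c(OC)c(OC(=O)C(C)(C)C)c1-c1c(/C=C/C)cc(OC)c(OC)c1OC)C(=O)OC | intermediate
12 | methyl (aS,7'R,8R,8'R)-3-(2,2-dimethylpropanoyloxy)-4,5,3',4',5'-pentamethoxy-9-oxo-7',9-epoxy-2,2'-cyclolignane-8-carboxylate | COc1cc2c(c(OC(=O)C(C)(C)C)c1OC)-c1c(cc(OC)c(OC)c1OC)[C@@H]1OC(=O)[C@](C(=O)OC)(C2)[C@H]1C | intermediate
13 | (aS,7'R,8R,8'R)-3-(2,2-dimethylpropanoyloxy)-4,5,3',4',5'-pentamethoxy-2,2'-cyclolignano-9,7'-lactone | COc1cc2c(c(OC(=O)C(C)(C)C)c1OC)-c1c(cc(OC)c(OC)c1OC)[C@@H]1OC(=O)[C@H](C2)[C@H]1C | intermediate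
14 | (aS,7'R,8R,8'R)-4,5,3',4',5'-pentamethoxy-2,2'-cyclolignane-3,7',9-triol | COc1cc2c(c(O)c1OC)-c1c(cc(OC)c(OC)c1OC)[C@H](O)[C@H](C)[C@H](CO)C2 | intermediate
15 | (aS,7'R,8R,8'R)-7',9-epoxy-4,5,3',4',5'-pentamethoxy-2,2'-cyclolignan-3-ol | COc1cc2c(c(O)c1OC)-c1c(cc(OC)c(OC)c1OC)[C@@H]1OC[C@H](C2)[C@H]1C | target

## Step count and risks

Total step count: 11. Longest linear sequence: 11 steps (from 1; acid 5 enters in step 2).

Least certain steps:

Step 8 (key step). Three things are most likely to go wrong.
- Enolisation of the hindered tertiary malonate may be slow, so that the oxidant attacks the electron-rich styrene or arenes instead.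
- The malonyl radical may close onto ring B through a six-membered ipso attack, or add intermolecularly.
- The axis may erode at 70 °C.

The fallback generates the same radical reductively at room temperature and separates the ionic step. It sets out from 11. Bromination with CBr4 and DBU in CH2Cl2 would give dimethyl 2-bromo-2-{[(aS)-6-(2,2-dimethylpropanoyloxy)-4,5,4',5',6'-pentamethoxy-2'-[(E)-prop-1-enyl]biphenyl-2-yl]methyl}propanedioate F1. Irradiation with blue light in the presence of Ir(ppy)3 (1 mol%) in DMF should then give, by atom-transfer radical cyclisation, the eight-membered benzylic bromide F2. On warming in AcOH with NaOAc, F2 ionises and lactonises with loss of bromomethane. The fallback comes back to the route at 12. If the 8-endo addition itself fails, this fallback does not help.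

Step 4. The atroposelection may be modest, and slow reduction of the malonate esters may compete. The fallback sets out from 7. Reduction with NaBH4 in THF/MeOH would give the racemic alcohol F3 (the constitution of 8). A lipase-catalysed acylation of the CH2OH group with vinyl acetate, with the enzyme chosen so that the (aR)-atropisomer reacts, would leave (aS)-8 and give the (aR)-acetate F4. F4 can be returned to 7 by methanolysis (K2CO3, MeOH) and oxidation with MnO2 through the lactol. The fallback comes back at 8.

Step 3. The C–H palladation at the doubly flanked C2 may be sluggish, and protodebromination of ring B would then take over. The fallback makes the same bond by cross-coupling and sets out from 4 and 5.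
- ortho-Selective bromination of 4 (NBS, i-Pr2NH 10 mol%, CH2Cl2) would give dimethyl 2-[(2-bromo-3-hydroxy-4,5-dimethoxyphenyl)methyl]propanedioate F5.
- Acid 5 would be converted into its methyl ester F6 (MeOH, H2SO4) and then into the pinacol boronate F7 (B2pin2, Pd(dppf)Cl2, KOAc).
- Suzuki–Miyaura coupling of F5 and F7 (Pd(OAc)2, SPhos, K3PO4, toluene/water, 100 °C) should give the biaryl hydroxy ester F8, which lactonises on warming with TsOH.

The fallback comes back at 7.

Step 9. Formation of the bridgehead enolate may be too slow, so that the ester is only cleaved or the lactone opens. The fallback removes the carboxyl group through a radical and sets out from 12. Me3SnOH in 1,2-dichloroethane at 80 °C would give the lactone acid F9. Coupling with N-hydroxypyridine-2-thione (DCC) would give the thiohydroxamate ester F10. Photolysis of F10 with t-BuSH (Barton decarboxylation) should give the C8–H lactone, the hydrogen entering at the bridgehead from the only open side. The fallback comes back at 13.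

Step 11. The C7' cation may lose a proton to give the C7'=C8' alkene, and reprotonation of that alkene would scramble C8'. The fallback avoids the cation and sets out from 14. Mitsunobu cyclodehydration (PPh3, DIAD, THF, high dilution) activates the primary C9 hydroxyl, which is displaced by the C7' oxygen with retention at C7'; the phenol cannot reach C9 within the molecule. The fallback makes no new compound and comes back at 15.

## Further compounds

F1 | step 8 | dimethyl 2-bromo-2-{[(aS)-6-(2,2-dimethylpropanoyloxy)-4,5,4',5',6'-pentamethoxy-2'-[(E)-prop-1-enyl]biphenyl-2-yl]methyl}propanedioate | COC(=O)C(Br)(Cc1cc(OC)c(OC)c(OC(=O)C(C)(C)C)c1-c1c(/C=C/C)cc(OC)c(OC)c1OC)C(=O)OC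
F2 | step 8 | dimethyl (aS,8'R)-7'-bromo-3-(2,2-dimethylpropanoyloxy)-4,5,3',4',5'-pentamethoxy-2,2'-cyclolignane-8,8-dicarboxylate (C9 is one of the two ester carbons; configuration at C7' open) | COc1cc2c(c(OC(=O)C(C)(C)C)c1OC)-c1c(cc(OC)c(OC)c1OC)C(Br)[C@H](C)C(C(=O)OC)(C(=O)OC)C2
F3 | step 4 | racemic dimethyl 2-{[6-hydroxy-2'-(hydroxymethyl)-4,5,4',5',6'-pentamethoxybiphenyl-2-yl]methyl}propanedioate | COC(=O)C(Cc1cc(OC)c(OC)c(O)c1-c1c(CO)cc(OC)c(OC)c1OC)C(=O)OC
F4 | step 4 | dimethyl 2-{[(aR)-2'-(acetoxymethyl)-6-hydroxy-4,5,4',5',6'-pentamethoxybiphenyl-2-yl]methyl}propanedioate | COC(=O)C(Cc1cc(OC)c(OC)c(O)c1-c1c(COC(C)=O)cc(OC)c(OC)c1OC)C(=O)OC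
F5 | step 3 | dimethyl 2-[(2-bromo-3-hydroxy-4,5-dimethoxyphenyl)methyl]propanedioate | COC(=O)C(Cc1cc(OC)c(OC)c(O)c1Br)C(=O)OC
F6 | step 3 | methyl 2-bromo-3,4,5-trimethoxybenzoate | COC(=O)c1cc(OC)c(OC)c(OC)c1Br
F7 | step 3 | methyl 3,4,5-trimethoxy-2-(4,4,5,5-tetramethyl-1,3,2-dioxaborolan-2-yl)benzoate | COC(=O)c1cc(OC)c(OC)c(OC)c1B1OC(C)(C)C(C)(C)O1
F8 | step 3 | dimethyl 2-{[6-hydroxy-4,5,4',5',6'-pentamethoxy-2'-(methoxycarbonyl)biphenyl-2-yl]methyl}propanedioate | COC(=O)C(Cc1cc(OC)c(OC)c(O)c1-c1c(C(=O)OC)cc(OC)c(OC)c1OC)C(=O)OC
F9 | step 9 | (aS,7'R,8R,8'R)-3-(2,2-dimethylpropanoyloxy)-4,5,3',4',5'-pentamethoxy-9-oxo-7',9-epoxy-2,2'-cyclolignane-8-carboxylic acid | COc1cc2c(c(OC(=O)C(C)(C)C)c1OC)-c1c(cc(OC)c(OC)c1OC)[C@@H]1OC(=O)[C@](C(O)=O)(C2)[C@H]1C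
F10 | step 9 | 2-thioxopyridin-1(2H)-yl (aS,7'R,8S,8'R)-3-(2,2-dimethylpropanoyloxy)-4,5,3',4',5'-pentamethoxy-9-oxo-7',9-epoxy-2,2'-cyclolignane-8-carboxylate | COc1cc2c(c(OC(=O)C(C)(C)C)c1OC)-c1c(cc(OC)c(OC)c1OC)[C@@H]1OC(=O)[C@](C(=O)ON3C=CC=CC3=S)(C2)[C@H]1C
F0 | step 11 | none | none
A1 | alternative 1 | (2R,3R,4R)-4-{[3-(benzyloxy)-2-bromo-4,5-dimethoxyphenyl]methyl}-2-(2-bromo-3,4,5-trimethoxyphenyl)-3-methyloxolane | COc1cc(c(Br)c(OC)c1OC)[C@@H]1OC[C@H](Cc2cc(OC)c(OC)c(OCc3ccccc3)c2Br)[C@H]1C
A2 | alternative 2 | (3R,4R)-4-{[6-(benzyloxy)-4,5,2',3',4'-pentamethoxybiphenyl-2-yl]methyl}-3-methyloxolan-2-ol | COc1ccc(c(OC)c1OC)-c1c(OCc2ccccc2)c(OC)c(OC)cc1C[C@H]1COC(O)[C@@H]1C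
A3 | alternative 3 | methyl (Z)-2-{[(aS)-6-(2,2-dimethylpropanoyloxy)-2'-formyl-4,5,4',5',6'-pentamethoxybiphenyl-2-yl]methyl}but-2-enoate | C/C=C(/Cc1cc(OC)c(OC)c(OC(=O)C(C)(C)C)c1-c1c(C=O)cc(OC)c(OC)c1OC)C(=O)OC
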